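## Retrosynthetic overview

- The target is taken back to its hepta-O-benzyl ether, then to the corresponding C4 ketone (cis-selective hydride reduction), then to 5,7,3′,4′-tetra-O-benzyl-(2R,3R)-dihydroquercetin and tri-O-benzylgallic acid (esterification of the 3-OH).
- The pyranone ring (O1–C2–C3–C4–C4a–C8a) is made from a racemic seven-membered acetal, a 2-aryl-1,3-benzodioxepin-5(4H)-one (ring O1–C2–O3–C4–C5(=O)–C5a–C9a). C2 shifts from the acetal oxygen O3 to the ketone α-carbon and O3 leaves the ring to become the 3-OH. This ring contraction 7→6 forms the C2–C3 bond and sets C2 and C3, with both enantiomers of the acetal converging.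
- Enabling feature: C2 lies between the ring oxygen O1 and the electron-rich catechol ring, so it can be an oxocarbenium carbon. C3 carries an oxygen and is α to C4, which at the ketone level makes it an enol carbon. The C2–C3 bond is therefore the retron of an O→C 1,2-shift.
- The acetal comes from acetalisation of a 2-hydroxyaryl hydroxymethyl ketone with 3,4-bis(benzyloxy)benzaldehyde; the ketol comes from 2′,4′,6′-trihydroxyacetophenone by benzylation and Rubottom oxidation.
- Ring order: the A, B and galloyl rings are bought; the dioxepinone ring is closed in step 3 and contracted to the pyranone ring in step 4.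

Key step: step 4

Assumption: the sense of induction of the chiral acid in step 4 cannot be derived from a close precedent; the route is written for the catalyst enantiomer that leads to the (2R,3R) series.

## Route

Step 1
Reactants: 1 2′,4′,6′-trihydroxyacetophenone
Product: 2 1-[2,4-bis(benzyloxy)-6-hydroxyphenyl]ethan-1-one
Conditions: BnBr (2.1 equiv), K2CO3, DMF, rt
Reagents that add atoms: benzyl bromide, BrCc1ccccc1
Why: Williamson ether synthesis in which the 4-OH and one ortho-OH are alkylated while the remaining ortho-OH is held back by its hydrogen bond to the acetyl carbonyl, so that exactly the phenol needed for the later acetal stays free.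

Step 2
Reactants: 2 1-[2,4-bis(benzyloxy)-6-hydroxyphenyl]ethan-1-one
Product: 5 1-[2,4-bis(benzyloxy)-6-hydroxyphenyl]-2-hydroxyethan-1-one, via bis-TMS enol ether 3 (not isolated), via α-silyloxy ketone 4 (not isolated)
Conditions: TMSOTf, Et3N, CH2Cl2, 0 °C, pentane filtration; mCPBA, CH2Cl2, −20 °C; 1 M HCl, THF, rt
Reagents that add atoms: mCPBA, O=C(OO)c1cccc(Cl)c1 (the new oxygen); TMSOTf, C[Si](C)(C)OS(=O)(=O)C(F)(F)F (silyl groups of 3 and 4 only, lost on hydrolysis)
Why: Rubottom oxidation, in which soft enolisation can only go towards the methyl group and at the same time masks the phenol as its silyl ether (so that closure to a benzofuranone cannot interfere), the silyl enol ether is epoxidised, the silyl group shifts to the new oxygen and mild acid frees both hydroxyl groups.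

Step 3
Reactants: 5 1-[2,4-bis(benzyloxy)-6-hydroxyphenyl]-2-hydroxyethan-1-one, 6 3,4-bis(benzyloxy)benzaldehyde
Product: 8 (±)-6,8-bis(benzyloxy)-2-[3,4-bis(benzyloxy)phenyl]-1,3-benzodioxepin-5(4H)-one, via dimethyl acetal 7 (not isolated)
Conditions: 6, HC(OMe)3 (1.1 equiv), PPTS (cat.), CH2Cl2, rt, evaporation; then 5, PPTS (cat.), PhMe, 5 Å MS, 50 °C
Reagents that add atoms: trimethyl orthoformate, COC(OC)OC (methoxy groups of 7 only)
Why: Acid-catalysed transacetalisation in which the primary alcohol exchanges first and the phenol then closes the seven-membered ring on the aryl-stabilised oxocarbenium ion, driven by uptake of methanol on the sieves and run with an acid too weak to start C–C bond formation; the acetal centre forms as a racemate, which is without consequence because step 4 erases it.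

Step 4
Reactants: 8 (±)-6,8-bis(benzyloxy)-2-[3,4-bis(benzyloxy)phenyl]-1,3-benzodioxepin-5(4H)-one
Product: 9 (2R,3R)-5,7-bis(benzyloxy)-2-[3,4-bis(benzyloxy)phenyl]-3-hydroxy-2,3-dihydro-4H-chromen-4-one
Conditions: 3,3′-bis(2,4,6-triisopropylphenyl)-1,1′-binaphthyl-2,2′-diyl N-triflylphosphoramide (5 mol%, using the enantiomer that gives (2R,3R)-9), PhMe, 4 Å MS, −20 °C to rt, Ar
Reagents that add atoms: none
Why: Proposed new method: the strong chiral acid protonates the alkyl-type acetal oxygen O3 of 8, and C2–O3 heterolysis, assisted by the 4-benzyloxyphenyl group, gives an O-aryl oxocarbenium ion that stays tethered through O1 to the released α-hydroxy ketone and paired with the chiral anion, which also mediates enolisation towards the CH2 group (C4 of 8); this enol carbon attacks the cationic C2, so that C2 moves from O3 to the neighbouring carbon (net 1,2-shift) and O3 leaves the ring to become the 3-OH of 9 (ring contraction 7→6). The closest known reaction types are the Petasis–Ferrier and related acid-mediated O→C rearrangements of cyclic enol acetals, the [1,2]-Wittig rearrangement of acetals and chiral-anion-controlled additions of enols to oxocarbenium ions; a 1,2-shift onto the α-carbon of a ketone under chiral acid control has no direct precedent. The pyranone ring closes in a 6-(enolendo)-endo-trig mode. C2 is set by the chiral counter-anion, which differentiates the faces of the planar cation, and because ionisation erases the acetal stereocentre both enantiomers of 8 should converge on one product; C3 follows from a half-chair transition state with aryl and hydroxyl pseudo-equatorial, and a 2,3-cis isomer can still reach the trans series by acid-catalysed enolisation, C3 being α to the ketone. The step needs productive C2–O3 cleavage and C-attack at the α-carbon: C2–O1 cleavage and O-recombination are reversible and only return 8, and attack through the carbonyl carbon would be a 5-endo closure to a less stable α-hydroxy aldehyde, whereas the intended path ends in a conjugated aryl ketone in a six-membered ring.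

Step 5
Reactants: 9 (2R,3R)-5,7-bis(benzyloxy)-2-[3,4-bis(benzyloxy)phenyl]-3-hydroxy-2,3-dihydro-4H-chromen-4-one, 10 3,4,5-tris(benzyloxy)benzoic acid
Product: 11 (2R,3R)-5,7-bis(benzyloxy)-2-[3,4-bis(benzyloxy)phenyl]-4-oxo-3,4-dihydro-2H-chromen-3-yl 3,4,5-tris(benzyloxy)benzoate
Conditions: DCC, DMAP (cat.), CH2Cl2, 0 °C to rt, Ar
Reagents that add atoms: none
Why: Steglich esterification of the secondary 3-OH through the acylpyridinium ion, which forms the ester without breaking a bond at C3 and at a temperature at which neither enolisation at C3 nor β-elimination of the ring oxygen should compete.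

Step 6
Reactants: 11 (2R,3R)-5,7-bis(benzyloxy)-2-[3,4-bis(benzyloxy)phenyl]-4-oxo-3,4-dihydro-2H-chromen-3-yl 3,4,5-tris(benzyloxy)benzoate
Product: 12 (2R,3S,4S)-5,7-bis(benzyloxy)-2-[3,4-bis(benzyloxy)phenyl]-4-hydroxy-3,4-dihydro-2H-chromen-3-yl 3,4,5-tris(benzyloxy)benzoate
Conditions: L-Selectride, THF, −78 °C; AcOH quench at −78 °C, no oxidative work-up
Reagents that add atoms: none
Why: Substrate-controlled reduction with a bulky trialkylborohydride, which should avoid the axial trajectory (syn to the axial H-2) and add along the equatorial direction of the half-chair, so that the new C4–OH is axial and cis to the 3-O-galloyl group (4S); the aryl ester is inert at −78 °C and the cold acidic quench protonates the alkoxide before acyl transfer can occur.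

Step 7
Reactants: 12 (2R,3S,4S)-5,7-bis(benzyloxy)-2-[3,4-bis(benzyloxy)phenyl]-4-hydroxy-3,4-dihydro-2H-chromen-3-yl 3,4,5-tris(benzyloxy)benzoate
Product: 13 (2R,3S,4S)-2-(3,4-dihydroxyphenyl)-4,5,7-trihydroxy-3,4-dihydro-2H-chromen-3-yl 3,4,5-trihydroxybenzoate
Conditions: H2 (1 atm), 20% Pd(OH)2/C, THF–MeOH, rt; filtration under Ar, evaporation below 30 °C
Reagents that add atoms: none
Why: Hydrogenolysis of the seven O-benzyl ethers under neutral conditions, in which the ester, the C2–O1 bond and the secondary C4–OH are expected to persist if the reaction is stopped after uptake of seven equivalents of hydrogen; no stereocentre is touched.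

## Compound list

1 | 2′,4′,6′-trihydroxyacetophenone | CC(=O)c1c(O)cc(O)cc1O | starting material
2 | 1-[2,4-bis(benzyloxy)-6-hydroxyphenyl]ethan-1-one | CC(=O)c1c(O)cc(OCc2ccccc2)cc1OCc1ccccc1 | intermediate
3 | {1-[2,4-bis(benzyloxy)-6-(trimethylsilyloxy)phenyl]ethenyloxy}trimethylsilane | C=C(O[Si](C)(C)C)c1c(O[Si](C)(C)C)cc(OCc2ccccc2)cc1OCc1ccccc1 | intermediate
4 | 1-[2,4-bis(benzyloxy)-6-(trimethylsilyloxy)phenyl]-2-(trimethylsilyloxy)ethan-1-one | O=C(CO[Si](C)(C)C)c1c(O[Si](C)(C)C)cc(OCc2ccccc2)cc1OCc1ccccc1 | intermediate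
5 | 1-[2,4-bis(benzyloxy)-6-hydroxyphenyl]-2-hydroxyethan-1-one | O=C(CO)c1c(O)cc(OCc2ccccc2)cc1OCc1ccccc1 | intermediate
6 | 3,4-bis(benzyloxy)benzaldehyde | O=Cc1ccc(OCc2ccccc2)c(OCc2ccccc2)c1 | starting material
7 | 3,4-bis(benzyloxy)benzaldehyde dimethyl acetal | COC(OC)c1ccc(OCc2ccccc2)c(OCc2ccccc2)c1 | intermediate
8 | (±)-6,8-bis(benzyloxy)-2-[3,4-bis(benzyloxy)phenyl]-1,3-benzodioxepin-5(4H)-one | O=C1COC(c2ccc(OCc3ccccc3)c(OCc3ccccc3)c2)Oc2cc(OCc3ccccc3)cc(OCc3ccccc3)c21 | intermediate
9 | (2R,3R)-5,7-bis(benzyloxy)-2-[3,4-bis(benzyloxy)phenyl]-3-hydroxy-2,3-dihydro-4H-chromen-4-one | O[C@@H]1[C@@H](c2ccc(OCc3ccccc3)c(OCc3ccccc3)c2)Oc2cc(OCc3ccccc3)cc(OCc3ccccc3)c2C1=O | intermediate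
10 | 3,4,5-tris(benzyloxy)benzoic acid | OC(=O)c1cc(OCc2ccccc2)c(OCc2ccccc2)c(OCc2ccccc2)c1 | starting material
11 | (2R,3R)-5,7-bis(benzyloxy)-2-[3,4-bis(benzyloxy)phenyl]-4-oxo-3,4-dihydro-2H-chromen-3-yl 3,4,5-tris(benzyloxy)benzoate | O=C(O[C@@H]1[C@@H](c2ccc(OCc3ccccc3)c(OCc3ccccc3)c2)Oc2cc(OCc3ccccc3)cc(OCc3ccccc3)c2C1=O)c1cc(OCc2ccccc2)c(OCc2ccccc2)c(OCc2ccccc2)c1 | intermediate
12 | (2R,3S,4S)-5,7-bis(benzyloxy)-2-[3,4-bis(benzyloxy)phenyl]-4-hydroxy-3,4-dihydro-2H-chromen-3-yl 3,4,5-tris(benzyloxy)benzoate | O=C(O[C@@H]1[C@@H](c2ccc(OCc3ccccc3)c(OCc3ccccc3)c2)Oc2cc(OCc3ccccc3)cc(OCc3ccccc3)c2[C@@H]1O)c1cc(OCc2ccccc2)c(OCc2ccccc2)c(OCc2ccccc2)c1 | intermediate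
13 | (2R,3S,4S)-2-(3,4-dihydroxyphenyl)-4,5,7-trihydroxy-3,4-dihydro-2H-chromen-3-yl 3,4,5-trihydroxybenzoate | O=C(O[C@@H]1[C@@H](c2ccc(O)c(O)c2)Oc2cc(O)cc(O)c2[C@@H]1O)c1cc(O)c(O)c(O)c1 | target

## Step count and risks

Total steps: 7. Longest linear sequence: 7 steps (1 to 13); 6 and 10 are bought.

**Step 4 (ring contraction).** The ion pair may only recombine at oxygen and return the acetal, the C–C bond may form without facial control, or the product may lose configuration at C2 by reversible ionisation under the strong acid. The fallback uses known chemistry, sets out from 2 and 6 and comes back at 9; the pyranone ring is then closed directly.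
- 2 is converted with MOMCl and NaH in DMF into 1-[2,4-bis(benzyloxy)-6-(methoxymethoxy)phenyl]ethan-1-one F1.
- Claisen–Schmidt condensation with 6 (KOH, EtOH) gives (E)-1-[2,4-bis(benzyloxy)-6-(methoxymethoxy)phenyl]-3-[3,4-bis(benzyloxy)phenyl]prop-2-en-1-one F2.
- Juliá–Colonna epoxidation (poly-L-leucine, urea–H2O2, DBU, THF) should give the (αR,βS)-epoxide [2,4-bis(benzyloxy)-6-(methoxymethoxy)phenyl]{(2R,3S)-3-[3,4-bis(benzyloxy)phenyl]oxiran-2-yl}methanone F3.
- HCl in MeOH–THF at 50 °C removes the MOM group and lets the phenol open the epoxide at the benzylic carbon (6-endo, trans product favoured, C3 untouched) to give 9.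

**Step 3 (seven-membered acetal).** Ring closure may stall at acyclic mixed acetals or oligomers, because the hydrogen-bonded phenol is a poor nucleophile and the equilibrium for the seven-membered ring may be unfavourable; prolonged acid contact may also start a racemic rearrangement. The fallback replaces the equilibrium transacetalisation by an irreversible silyl-transfer acetalisation. It sets out from 4, kept from step 2 by non-aqueous work-up instead of hydrolysis, and from 6. Catalytic TMSOTf in CH2Cl2 at −78 °C joins the two silyl ethers of 4 to the aldehyde, driven by formation of the disiloxane, and comes back at 8. This fallback makes no new compound (F0).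

**Step 7 (global hydrogenolysis).** The activated benzylic C4–O bond may be cleaved by over-reduction, and the C4 centre may ionise during the long deprotection. The fallback removes the benzyl groups while C4 is still a ketone; it sets out from 11 and comes back at 13.
- Hydrogenolysis of 11 (H2, Pd(OH)2/C, THF–MeOH) gives (2R,3R)-2-(3,4-dihydroxyphenyl)-5,7-dihydroxy-4-oxo-3,4-dihydro-2H-chromen-3-yl 3,4,5-trihydroxybenzoate F4.
- F4 is persilylated in the flask with N,O-bis(trimethylsilyl)acetamide to the hepta-O-trimethylsilyl ketone F5.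
- F5 is reduced with L-Selectride at −78 °C to the hepta-O-trimethylsilyl (2R,3S,4S)-alcohol F6.
- F6 is desilylated by dilute citric acid in aqueous THF to give 13.

## Further compounds

F1 | step 4 | 1-[2,4-bis(benzyloxy)-6-(methoxymethoxy)phenyl]ethan-1-one | CC(=O)c1c(OCOC)cc(OCc2ccccc2)cc1OCc1ccccc1
F2 | step 4 | (E)-1-[2,4-bis(benzyloxy)-6-(methoxymethoxy)phenyl]-3-[3,4-bis(benzyloxy)phenyl]prop-2-en-1-one | O=C(/C=C/c1ccc(OCc2ccccc2)c(OCc2ccccc2)c1)c1c(OCOC)cc(OCc2ccccc2)cc1OCc1ccccc1
F3 | step 4 | [2,4-bis(benzyloxy)-6-(methoxymethoxy)phenyl]{(2R,3S)-3-[3,4-bis(benzyloxy)phenyl]oxiran-2-yl}methanone | O=C([C@@H]1O[C@H]1c1ccc(OCc2ccccc2)c(OCc2ccccc2)c1)c1c(OCOC)cc(OCc2ccccc2)cc1OCc1ccccc1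
F0 | step 3 | none | none
F4 | step 7 | (2R,3R)-2-(3,4-dihydroxyphenyl)-5,7-dihydroxy-4-oxo-3,4-dihydro-2H-chromen-3-yl 3,4,5-trihydroxybenzoate | O=C(O[C@@H]1[C@@H](c2ccc(O)c(O)c2)Oc2cc(O)cc(O)c2C1=O)c1cc(O)c(O)c(O)c1
F5 | step 7 | hepta-O-trimethylsilyl ether of F4 | O=C(O[C@@H]1[C@@H](c2ccc(O[Si](C)(C)C)c(O[Si](C)(C)C)c2)Oc2cc(O[Si](C)(C)C)cc(O[Si](C)(C)C)c2C1=O)c1cc(O[Si](C)(C)C)c(O[Si](C)(C)C)c(O[Si](C)(C)C)c1
F6 | step 7 | hepta-O-trimethylsilyl ether of 13 (phenols silylated, 4-OH free) | O=C(O[C@@H]1[C@@H](c2ccc(O[Si](C)(C)C)c(O[Si](C)(C)C)c2)Oc2cc(O[Si](C)(C)C)cc(O[Si](C)(C)C)c2[C@@H]1O)c1cc(O[Si](C)(C)C)c(O[Si](C)(C)C)c(O[Si](C)(C)C)c1
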